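**Strategy**

Everything rests on cutting the C4–C5 bond of ring A. Ring B (C5–C10, C14 on C10, oxygen at C6, isopropyl at C7) is a p-menthan-3-one, and ring A hangs on it through the ketol array C4(OH)–C5–C6(=O); C4 (retro-aldol), C5 and C7 (enolisation) are therefore all reversible, whereas quaternary C10 is not. One base-mediated aldol of a monocyclic 1,7-diketone, 3-methyl-3-(4-oxopentyl)-6-isopropylcyclohexanone made from (R)-piperitone with only C10 secure, should close ring A and let these three centres settle into the trans-decalin with equatorial isopropyl, equatorial C15 and axial 4-OH. Reduction at C6 and acylation with silyl-protected isoferulic acid complete the target.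

Key step: step 3

Remark: eudesmane numbering (C1–C15) is used for the decalins and for the corresponding carbons of their monocyclic precursors. Commercial (R)-piperitone is assumed to be of high optical purity, although its stereocentre is re-equilibrated in step 3, so the enantiomeric purity of the product is that set at C10 in step 2. In this numbering the ketol of step 3 is (4S,5R,7S,10R); C5 becomes S only after reduction of C6, by a change of substituent priority and not of geometry.

**Route**

Step 1
Reactants: 1 2-(3-chloropropyl)-2-methyl-1,3-dioxolane
Product: 2 [3-(2-methyl-1,3-dioxolan-2-yl)propyl]magnesium chloride (titrated solution)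
Conditions: Mg turnings (I2 crystal), THF, 45–50 °C; diluted with Et2O
Reagents that add atoms: magnesium, [Mg]
Why: Magnesium inserts into the primary C–Cl bond (Grignard reagent formation), and the dioxolane, which has no acidic or electrophilic site, is inert to the organomagnesium, which is why the chain ketone is carried in this masked form.

Step 2
Reactants: 2 [3-(2-methyl-1,3-dioxolan-2-yl)propyl]magnesium chloride; 3 (R)-(−)-piperitone
Product: 6 (3R,6R)-3-methyl-3-(4-oxopentyl)-6-(propan-2-yl)cyclohexan-1-one, via chloromagnesium enolate 4 (not isolated), via ketal ketone 5 (not isolated)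
Conditions: Cu(OTf)2 (4 mol %), chiral C2-symmetric 1,3-diaryl-4,5-diphenylimidazolinium salt (5 mol %, carbene precursor), 2 (1.3 equiv), Et2O, −30 → 0 °C, 3 added slowly; then 1 M HCl, THF, rt
Reagents that add atoms: water, O
Why: Copper-catalysed asymmetric conjugate addition of a Grignard reagent to a 3-methylcyclohex-2-enone under a chiral N-heterocyclic carbene ligand (the divalent copper salt being reduced by 2 to the active monovalent copper–carbene complex) is an established route to all-carbon quaternary centres, the ligand enantiomer being chosen so that the chain enters the face that makes C10 R, which is also the face favoured by axial attack cis to the pseudoequatorial isopropyl group of 3 (matched case); the regiodefined enolate 4 is protonated and the dioxolane of 5 hydrolysed by the aqueous acid, while the isopropyl carbon keeps the piperitone configuration until step 3 corrects it.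

Step 3
Reactants: 6 (3R,6R)-3-methyl-3-(4-oxopentyl)-6-(propan-2-yl)cyclohexan-1-one
Product: 8 4β-hydroxy-5α-eudesman-6-one, via C7-epimeric diketone 7 (not isolated)
Conditions: NaOMe (0.3 equiv), MeOH, 0 → 20 °C, until the isomer distribution is constant; AcOH quench at 0 °C
Reagents that add atoms: none
Why: Methoxide reversibly generates the C5 enolate of the ring ketone, which adds to the unhindered chain methyl ketone, forming the C4–C5 bond and closing ring A by a 6-(enolexo)-exo-trig aldol addition; the closest known reaction type is the ketol stage of a base-mediated annulation of a 1,7-diketone, here left fully reversible as in menthone–isomenthone and cis/trans-1-decalone equilibrations. Every aldolate can revert by retro-aldol and C5 and C7 epimerise through their enolates, so 6, its C7 epimer 7 and the ketol stereoisomers should interconvert, with quaternary C10 the only fixed reference. C5 is expected to settle trans to the C14 methyl (trans-decalin), C7 with its isopropyl equatorial (which inverts the centre brought in by piperitone), and C4 with C15 equatorial and the hydroxyl axial, because an axial OH syn to the axial C14 methyl is less costly than an axial methyl there and can hydrogen-bond to the C6 carbonyl. The selectivity required is thermodynamic: one ketol out of eight, in preference to the bridged aldol between the C3 enolate and the C6 carbonyl and to the dehydrated Δ4-enone. The first is secured by the axial C14 methyl on C10, the second by the strain and reversibility of the bicyclo[3.3.1]nonane ketol, and the third by sub-stoichiometric base, low temperature and the allylic strain between C15 and the C6 carbonyl that disfavours the enone.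

Step 4
Reactants: 8 4β-hydroxy-5α-eudesman-6-one
Product: 9 5α-eudesmane-4β,6β-diol
Conditions: Et2BOMe (1.1 equiv), THF–MeOH 4:1, −78 °C; NaBH4 (1.5 equiv), −78 °C; AcOH quench, MeOH co-evaporation
Reagents that add atoms: none
Why: Narasaka–Prasad reduction, in which the diethylboron chelate ties the axial 4β-oxygen to the C6 carbonyl and so excludes internal hydride delivery and retro-aldol, and borohydride then attacks from outside on the α face, the only open one because the axial C14 methyl and the 4β-oxygen flank the β face (the sense known from hydride reduction of 6-oxo steroids), giving the axial 6β-alcohol (6R), that is the syn-1,3-diol.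

Step 5
Reactants: 10 isoferulic acid
Product: 12 O-TBS-isoferulic acid, via bis-silyl compound 11 (not isolated)
Conditions: TBSCl (2.5 equiv), imidazole, DMF, rt; then AcOH–THF–H2O 3:1:1, rt
Reagents that add atoms: tert-butyldimethylsilyl chloride, CC(C)(C)[Si](C)(C)Cl
Why: Silylation of both acidic oxygens followed by mild aqueous acid, which hydrolyses the very labile silyl ester of 11 but not the aryl silyl ether, is the usual access to O-silyl hydroxycinnamic acids and leaves the E alkene untouched.

Step 6
Reactants: 9 5α-eudesmane-4β,6β-diol; 12 O-TBS-isoferulic acid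
Product: 14 4β-hydroxyeudesman-6β-yl O-TBS-isoferulate, via mixed anhydride 13 (not isolated)
Conditions: 12 (1.5 equiv), 2,4,6-Cl3C6H2COCl, Et3N, toluene, rt; then 9, DMAP (2 equiv), toluene, rt → 60 °C
Reagents that add atoms: none
Why: Yamaguchi esterification, in which DMAP attacks the unhindered cinnamoyl carbonyl of mixed anhydride 13 and the resulting acylpyridinium acylates the secondary 6β-hydroxyl of 9, whereas the tertiary 4β-hydroxyl is too hindered to react and the phenol is masked, so neither diacylation nor oligomerisation is expected and no stereocentre is touched.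

Step 7
Reactants: 14 4β-hydroxyeudesman-6β-yl O-TBS-isoferulate
Product: 15 4β-hydroxyeudesman-6β-yl isoferulate (target)
Conditions: TBAF (1.1 equiv), AcOH (1.2 equiv), THF, 0 °C
Reagents that add atoms: none
Why: Fluoride cleaves the aryl silicon–oxygen bond far faster than it attacks the hindered cinnamate, and the acetic acid buffer keeps the liberated phenoxide from promoting ester cleavage, so the free phenol should be released with all five stereocentres and the E alkene intact.

**Compound list**

1 | 2-(3-chloropropyl)-2-methyl-1,3-dioxolane | CC1(CCCCl)OCCO1 | starting material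
2 | [3-(2-methyl-1,3-dioxolan-2-yl)propyl]magnesium chloride | CC1(CCC[Mg]Cl)OCCO1 | intermediate
3 | (R)-(−)-piperitone, (6R)-3-methyl-6-(propan-2-yl)cyclohex-2-en-1-one | CC1=CC(=O)[C@@H](C(C)C)CC1 | starting material
4 | chloromagnesium enolate of 5 (enolate double bond C5=C6) | Cl[Mg]OC1=C[C@](C)(CCCC2(C)OCCO2)CC[C@@H]1C(C)C | intermediate
5 | (3R,6R)-3-methyl-3-[3-(2-methyl-1,3-dioxolan-2-yl)propyl]-6-(propan-2-yl)cyclohexan-1-one | O=C1C[C@](C)(CCCC2(C)OCCO2)CC[C@@H]1C(C)C | intermediate
6 | (3R,6R)-3-methyl-3-(4-oxopentyl)-6-(propan-2-yl)cyclohexan-1-one | O=C1C[C@](C)(CCCC(C)=O)CC[C@@H]1C(C)C | intermediate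
7 | (3R,6S)-3-methyl-3-(4-oxopentyl)-6-(propan-2-yl)cyclohexan-1-one (C7 epimer of 6, direct seco form of 8) | O=C1C[C@](C)(CCCC(C)=O)CC[C@H]1C(C)C | intermediate
8 | (4S,5R,7S,10R)-4β-hydroxy-5α-eudesman-6-one (trans-decalin, axial 4-OH, equatorial isopropyl) | O=C1[C@@H]2[C@](C)(CCC[C@]2(C)O)CC[C@H]1C(C)C | intermediate
9 | (4S,5S,6R,7S,10R)-5α-eudesmane-4β,6β-diol | O[C@H]1[C@@H]2[C@](C)(CCC[C@]2(C)O)CC[C@H]1C(C)C | intermediate
10 | isoferulic acid, (E)-3-(3-hydroxy-4-methoxyphenyl)prop-2-enoic acid | COc1ccc(/C=C/C(=O)O)cc1O | starting material
11 | tert-butyldimethylsilyl (E)-3-[3-(tert-butyldimethylsilyloxy)-4-methoxyphenyl]prop-2-enoate | COc1ccc(/C=C/C(=O)O[Si](C)(C)C(C)(C)C)cc1O[Si](C)(C)C(C)(C)C | intermediate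
12 | (E)-3-[3-(tert-butyldimethylsilyloxy)-4-methoxyphenyl]prop-2-enoic acid | COc1ccc(/C=C/C(=O)O)cc1O[Si](C)(C)C(C)(C)C | intermediate
13 | mixed anhydride of 12 with 2,4,6-trichlorobenzoic acid | COc1ccc(/C=C/C(=O)OC(=O)c2c(Cl)cc(Cl)cc2Cl)cc1O[Si](C)(C)C(C)(C)C | intermediate
14 | (4S,5S,6R,7S,10R)-4β-hydroxyeudesman-6β-yl (E)-3-[3-(tert-butyldimethylsilyloxy)-4-methoxyphenyl]prop-2-enoate | COc1ccc(/C=C/C(=O)O[C@H]2[C@@H]3[C@](C)(CCC[C@]3(C)O)CC[C@H]2C(C)C)cc1O[Si](C)(C)C(C)(C)C | intermediate
15 | (4S,5S,6R,7S,10R)-4β-hydroxyeudesman-6β-yl isoferulate | COc1ccc(/C=C/C(=O)O[C@H]2[C@@H]3[C@](C)(CCC[C@]3(C)O)CC[C@H]2C(C)C)cc1O | target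

**Step count**

Total: 7 steps. Longest linear sequence: 6 steps (steps 1, 2, 3, 4, 6, 7 from compound 1).

**Steps most likely to fail**

1. Step 3. The equilibration may not converge: several ketol stereoisomers may remain, in particular at the ring fusion or at the isopropyl carbon. Water may also be lost irreversibly once the C5 enolate of the ketol forms. The fallback replaces thermodynamic control by a kinetic, stereospecific sequence from 6 to 8. Diketone 6 is deliberately driven through to the conjugated enone by aldol condensation (KOH, MeOH, reflux), giving eudesm-4-en-6-one F1, in which only the enolisable isopropyl carbon is left to equilibrate. i-Bu2AlH at −78 °C should reduce F1 from the α face, anti to the C14 methyl, to eudesm-4-en-6β-ol F2. Hydroxyl-directed epoxidation (VO(acac)2, t-BuOOH) then places the oxygen on the β face of C4 and gives 4β,5β-epoxyeudesman-6β-ol F3. Dess–Martin oxidation gives 4β,5β-epoxyeudesman-6-one F4. SmI2 (divalent samarium) in THF–MeOH at −78 °C cleaves the C5–O bond of this α,β-epoxy ketone, and axial protonation of the samarium enolate on the α face should return the trans-fused ketol 8.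

2. Step 2. Addition at the β,β-disubstituted carbon of an α'-branched enone may be slow relative to carbonyl attack or enolisation of 3, or facial control may be insufficient; any C10 epimer becomes the enantiomer after step 3. At the stage of 5 or 6 that epimer is still a diastereomer, so it can be assayed on an aliquot quenched with NH4Cl and removed before step 3. The fallback makes methyl the transferred group. Grignard reagent 2 is added to the carbonyl of commercial racemic 4-isopropylcyclohex-2-en-1-one (cryptone) to give the tertiary allylic alcohol 1-[3-(2-methyl-1,3-dioxolan-2-yl)propyl]-4-(propan-2-yl)cyclohex-2-en-1-ol F5. Babler–Dauben oxidative transposition with pyridinium chlorochromate [C5H5NH][CrO3Cl] (hexavalent chromium, NaOAc buffer) gives 3-[3-(2-methyl-1,3-dioxolan-2-yl)propyl]-6-(propan-2-yl)cyclohex-2-en-1-one F6. Copper-catalysed asymmetric conjugate addition of Me3Al (copper thiophene-2-carboxylate Cu(O2CC4H3S), monovalent copper, chiral phosphoramidite, Et2O, −30 °C), an established quaternary-centre-forming method for 3-alkylcyclohexenones, should then give 5 together with its isopropyl epimer, the (3R,6S)-ketal ketone F7, both 10R. The acid treatment of step 2 converts them into 6 and 7, which enter step 3 together.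

3. Step 6. Acyl transfer to the 6β-hydroxyl, which is axial and flanked by the C14 methyl, the 4β-hydroxyl and the C7 isopropyl, may be too slow, so that the activated acid is consumed unproductively or the aryl silyl ether is lost on prolonged heating. The fallback builds the cinnamate on the alcohol. Diol 9 is acylated with the small diethylphosphonoacetic acid (DCC, DMAP, CH2Cl2), a coupling believed to run through a phosphonoketene and therefore tolerant of hindered alcohols, giving 4β-hydroxyeudesman-6β-yl diethylphosphonoacetate F8. Horner–Wadsworth–Emmons olefination of F8 with commercial 3-(tert-butyldimethylsilyloxy)-4-methoxybenzaldehyde under Masamune–Roush conditions (LiCl, DBU, MeCN) forms the E alkene and gives 14, which is desilylated as in step 7.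

**Further compounds**

F1 | step 3 | (7S,10R)-eudesm-4-en-6-one | O=C1C2=C(C)CCC[C@]2(C)CC[C@H]1C(C)C
F2 | step 3 | (6R,7S,10R)-eudesm-4-en-6β-ol | O[C@H]1C2=C(C)CCC[C@]2(C)CC[C@H]1C(C)C
F3 | step 3 | 4β,5β-epoxyeudesman-6β-ol | O[C@H]1[C@]23O[C@@]2(C)CCC[C@]3(C)CC[C@H]1C(C)C
F4 | step 3 | 4β,5β-epoxyeudesman-6-one | O=C1[C@]23O[C@@]2(C)CCC[C@]3(C)CC[C@H]1C(C)C
F5 | step 2 | 1-[3-(2-methyl-1,3-dioxolan-2-yl)propyl]-4-(propan-2-yl)cyclohex-2-en-1-ol (stereoisomer mixture, both centres lost or re-equilibrated later) | OC1(CCCC2(C)OCCO2)C=CC(C(C)C)CC1
F6 | step 2 | 3-[3-(2-methyl-1,3-dioxolan-2-yl)propyl]-6-(propan-2-yl)cyclohex-2-en-1-one (racemic) | O=C1C=C(CCCC2(C)OCCO2)CCC1C(C)C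
F7 | step 2 | (3R,6S)-3-methyl-3-[3-(2-methyl-1,3-dioxolan-2-yl)propyl]-6-(propan-2-yl)cyclohexan-1-one | O=C1C[C@](C)(CCCC2(C)OCCO2)CC[C@H]1C(C)C
F8 | step 6 | 4β-hydroxyeudesman-6β-yl diethylphosphonoacetate | CCOP(=O)(OCC)CC(=O)O[C@H]1[C@@H]2[C@](C)(CCC[C@]2(C)O)CC[C@H]1C(C)C
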